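| flask | substrate | free catalyst | remark | time |
|---|---|---|---|---|
| delta | 0.79 M | 160 mM | run made earlier |  |
| beta | 0.79 M | 560 mM | run made earlier |  |
| zeta | 0.79 M | 2900 mM | run made earlier |  |
| alder | 0.79 M | 150 mM |  | 15 h |
| cedar | 0.79 M | 300 mM |  | 15 h |
| birch | 0.79 M | 600 mM |  | 15 h |
| maple | 0.79 M | 1200 mM |  | 15 h |
| oak | 0.79 M | 2500 mM |  | 15 h |

| run | time / h | product / % | substrate / % |
|---|---|---|---|
| delta | 1.00 | 0 | 76 |
| delta | 2.50 | 6 | 76 |
| delta | 5.00 | 11 | 70 |
| delta | 8.00 | 17 | 58 |
| delta | 10.0 | 21 | 58 |
| beta | 1.00 | 3 | 29 |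
| beta | 2.50 | 11 | 20 |
| beta | 5.00 | 32 | 5 |
| beta | 8.00 | 55 | 0 |
| beta | 10.0 | 60 | 1 |
| zeta | 0.833 | 1 | 2 |
| zeta | 1.50 | 6 | 1 |
| zeta | 3.00 | 15 | 1 |
| zeta | 6.00 | 23 | 0 |
| zeta | 10.0 | 22 | 1 |

(scatter of a reading: 2 percentage points)

- "hardly changes" means that all values lie within two and a half points (for a concentration: within two and a half percent of the largest)
- a step back or a flat step of under half a percent of the largest counts as no turn

- [product] at the end for alder, cedar, birch, maple, oak, in this order
- the shape of the row from first to last (falls all the way / hardly changes / rises all the way / rises, then falls / falls, then rises)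

1. Zeta held 5.18 times the free catalyst of beta, yet I saw its product stop at 23%, against 60% in beta. So I treated the row as two regimes and reckoned the low-catalyst side.

2. I took the turnover rate, meaning product made per hour per [free catalyst] charged. In delta, substrate fell from 76% to 58% while product climbed steadily, which I read as zero order in substrate.

3. I then defined the filling time: the [substrate] charged divided by the product of turnover rate and [free catalyst] charged. On the zero-order reading, and while substrate lasted, the percentage made was the run time over this filling time.

4. I asked which numbers had to be good. The substrate charge cancelled from that percentage, since delta had the same charge. Run time and [free catalyst] entered in simple proportion and were set exactly. The delta reading mattered: its scatter of 2 percentage points on 21% moved my outcome by 9.52%.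

5. Delta's last reading gave 0.104 h⁻¹, and beta at 8.00 h read 0.0970 h⁻¹. I froze the delta value.

6. Alder's filling time was 50.8 h, so I expected 29.5%, or 0.233 M. Cedar's was 25.4 h, so I expected 59.1%, or 0.467 M. Birch's, 12.7 h, lay inside the run, so my line ended there, and zeta pointed to a fall at higher [free catalyst].

7. The forecast gave 0.24 M, 0.41 M, 0.5 M, 0.34 M and 0.2 M, with the shape rises, then falls, holding that at low catalyst “time limits the result instead”. Its cedar value was lower than mine.

8. The flasks gave 0.247 M, 0.486 M, 0.514 M, 0.337 M and 0.148 M, with the shape rises, then falls.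

    substrate + free catalyst → catalyst intermediate A (k = 0.0210 L mol⁻¹ s⁻¹)
    catalyst intermediate A → catalyst intermediate B (k = 4.00 × 10⁻⁵ s⁻¹)
    catalyst intermediate B → free catalyst + product (k = 2.00 × 10⁻⁴ s⁻¹)
    free catalyst + product → spent catalyst A (k = 4.00 × 10⁻⁵ L mol⁻¹ s⁻¹)
    2 catalyst intermediate B → spent catalyst B (k = 1.40 × 10⁻⁵ L mol⁻¹ s⁻¹)
    free catalyst ⇌ dormant form (K = 0.380, k = 2.00 × 10⁻⁵ s⁻¹)

Alder reached 31.2% against the 29.5% from its filling time, and cedar reached 61.5% against 59.1%. Alder's filling time of 50.8 h lay beyond its 15 h, and at the end alder still held 50% of its substrate, while catalyst intermediate A, the resting state in alder, held 82.4% of the catalyst charged. The length of the run counted for alder: against 0.247 M at 15 h, a run to 150 h gave 0.640 M.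

(The runs are simulated on assumed constants; noise was put on by code.)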